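**Plan**

- Late cuts: the enoate ester and the two protecting groups. The isopropenyl group is written as an acetyl group (methylenation), and its axial, methyl-syn position is traced to a hydroxyl-directed hydrogenation of a ring-B enone.
- Central cut: in ring B the order is quaternary ring-fusion C(CH3) – CH2 – CH(isopropenyl) – CH(OH) – CH(O-acyl) – ring-fusion CH. The bond from the quaternary carbon to the ring-fusion CH and the bond from the isopropenyl-bearing carbon to the carbinol carbon are cut together (formal [3+3]).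
- Enabling feature: the quaternary carbon is γ and the isopropenyl-bearing carbon is α to the carbonyl that later becomes the isopropenyl group, so one 5-methylidene-hex-3-en-2-one unit can react twice (γ, then α). Its partner is a 2-alkoxy-2-enal, whose β-carbon becomes the ring-fusion CH and whose carbonyl becomes the carbinol.
- Forward: an acyclic chain is built from methyl (R)-3-methylglutarate. Ring A closes first (6-exo conjugate addition, quaternary centre) and ring B second (aldol/β-elimination) in the same flask.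
- Stereochemistry: the C-methyl centre comes from the chiral pool and the silyloxy carbinol from a Brown allylation. The quaternary centre, ring fusion and both oxygenated ring-B carbons arise in the key step (chair transition state, equilibration). The isopropenyl-bearing centre comes from directed hydrogenation.

Key step: step 13

Remark on the chemistry: ethyl 2-diazo-2-(diethoxyphosphoryl)acetate and (2E)-3-methylpent-2-enoic acid are taken as purchasable. The olefination product of step 8 is drawn as its Z isomer; either alkene isomer converges, because that carbon becomes sp3 and epimerizable in step 13.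

**Route**

Step 1
Reactants: 1 (3R)-5-methoxy-3-methyl-5-oxopentanoic acid
Product: 3 (4S)-4-methyloxan-2-one, via hydroxy acid 2 (not isolated)
Conditions: LiBH4, THF, 0 °C → rt; then aq. HCl, rt
Reagents that add atoms: none
Why: Chemoselective borohydride reduction of the ester beside the lithium carboxylate, then acid-promoted lactonization, leaves the stereocentre untouched and fixes the enantiomeric series by the choice of which carbonyl is reduced.

Step 2
Reactants: 3 (4S)-4-methyloxan-2-one
Product: 4 (3S)-5-hydroxy-N-methoxy-N,3-dimethylpentanamide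
Conditions: MeNHOMe·HCl, AlMe3, CH2Cl2, 0 °C → rt
Reagents that add atoms: N,O-dimethylhydroxylamine hydrochloride, CNOC.Cl
Why: Aluminium-amide aminolysis of the lactone gives the N-methoxy-N-methylamide, which stores this terminus at the aldehyde oxidation level and frees the primary alcohol.

Step 3
Reactants: 4 (3S)-5-hydroxy-N-methoxy-N,3-dimethylpentanamide
Product: 5 (3S)-N-methoxy-N,3-dimethyl-5-oxopentanamide
Conditions: DMP (triacetoxy periodinane), NaHCO3, CH2Cl2, rt
Reagents that add atoms: none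
Why: Periodinane oxidation of a primary alcohol to the aldehyde under buffered conditions that do not touch the amide.

Step 4
Reactants: 5 (3S)-N-methoxy-N,3-dimethyl-5-oxopentanamide
Product: 6 (3S,5R)-5-hydroxy-N-methoxy-N,3-dimethyloct-7-enamide
Conditions: (+)-Ipc2BOMe, allylMgBr, Et2O, 0 °C → rt; then 5, −78 °C; then NaOH, H2O2
Reagents that add atoms: allylmagnesium bromide, C=CC[Mg]Br
Why: Brown allylation transfers the allyl group through a chair six-membered transition state under reagent control and should set the 5R carbinol centre, the remote methyl centre having little influence.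

Step 5
Reactants: 6 (3S,5R)-5-hydroxy-N-methoxy-N,3-dimethyloct-7-enamide
Product: 7 (3S,5R)-5-[(tert-butyldimethylsilyl)oxy]-N-methoxy-N,3-dimethyloct-7-enamide
Conditions: TBSOTf, 2,6-lutidine, CH2Cl2, −78 → 0 °C
Reagents that add atoms: tert-butyldimethylsilyl trifluoromethanesulfonate, CC(C)(C)[Si](C)(C)OS(=O)(=O)C(F)(F)F
Why: Silylation of the secondary alcohol before it can lactonize onto the amide.

Step 6
Reactants: 7 (3S,5R)-5-[(tert-butyldimethylsilyl)oxy]-N-methoxy-N,3-dimethyloct-7-enamide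
Product: 9 (3S,5S)-5-[(tert-butyldimethylsilyl)oxy]-N-methoxy-N,3-dimethyl-7-oxoheptanamide, via ozonide 8 (not isolated)
Conditions: O3, CH2Cl2, −78 °C; then Me2S
Reagents that add atoms: ozone, [O-][O+]=O
Why: Ozonolysis of the only alkene with reductive work-up gives the β-silyloxy aldehyde.

Step 7
Reactants: 10 ethyl 2-diazo-2-(diethoxyphosphoryl)acetate; 11 (4-methoxyphenyl)methanol
Product: 12 ethyl 2-(diethoxyphosphoryl)-2-[(4-methoxyphenyl)methoxy]acetate
Conditions: Rh2(OAc)4 (1 mol %), benzene, 80 °C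
Reagents that add atoms: none
Why: Rhodium-carbenoid O–H insertion of the alcohol gives the α-alkoxy phosphonoacetate.

Step 8
Reactants: 9 (3S,5S)-5-[(tert-butyldimethylsilyl)oxy]-N-methoxy-N,3-dimethyl-7-oxoheptanamide; 12 ethyl 2-(diethoxyphosphoryl)-2-[(4-methoxyphenyl)methoxy]acetate
Product: 13 ethyl (2Z,5S,7S)-5-[(tert-butyldimethylsilyl)oxy]-9-[methoxy(methyl)amino]-2-[(4-methoxyphenyl)methoxy]-7-methyl-9-oxonon-2-enoate
Conditions: 12, LiN(SiMe3)2, THF, −78 °C; then 9, −78 → 0 °C
Reagents that add atoms: none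
Why: Horner–Wadsworth–Emmons olefination of the aldehyde by the phosphonate anion, which is far more acidic than the amide α-position, builds the α-alkoxy enoate.

Step 9
Reactants: 13 ethyl (2Z,5S,7S)-5-[(tert-butyldimethylsilyl)oxy]-9-[methoxy(methyl)amino]-2-[(4-methoxyphenyl)methoxy]-7-methyl-9-oxonon-2-enoate
Product: 14 (3S,5S,7Z)-5-[(tert-butyldimethylsilyl)oxy]-9-hydroxy-8-[(4-methoxyphenyl)methoxy]-3-methylnon-7-enal
Conditions: i-Bu2AlH (4 equiv), CH2Cl2, −78 °C
Reagents that add atoms: none
Why: One hydride reagent takes the enoate to the allylic alcohol and stops the N-methoxy-N-methylamide at the aldehyde through its stable chelated tetrahedral intermediate, which differentiates the two termini.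

Step 10
Reactants: 14 (3S,5S,7Z)-5-[(tert-butyldimethylsilyl)oxy]-9-hydroxy-8-[(4-methoxyphenyl)methoxy]-3-methylnon-7-enal
Product: 16 (3S,5S,7Z)-5-[(tert-butyldimethylsilyl)oxy]-9-hydroxy-8-[(4-methoxyphenyl)methoxy]-3-methyl-2-methylidenenon-7-enal, via Mannich base 15 (not isolated)
Conditions: CH2=NMe2+ I−, Et3N, CH2Cl2, rt
Reagents that add atoms: N,N-dimethylmethyleneiminium iodide, C=[N+](C)C.[I-]
Why: Mannich reaction at the only enolizable aldehyde followed by β-elimination of dimethylamine (α-methylenation) installs the methylene that will become the angular methyl group.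

Step 11
Reactants: 16 (3S,5S,7Z)-5-[(tert-butyldimethylsilyl)oxy]-9-hydroxy-8-[(4-methoxyphenyl)methoxy]-3-methyl-2-methylidenenon-7-enal
Product: 17 (3E,6S,8S,10Z)-8-[(tert-butyldimethylsilyl)oxy]-12-hydroxy-11-[(4-methoxyphenyl)methoxy]-6-methyl-5-methylidenedodeca-3,10-dien-2-one
Conditions: Ph3P=CHC(O)CH3, CH2Cl2, 40 °C
Reagents that add atoms: 1-(triphenyl-λ5-phosphanylidene)propan-2-one, CC(=O)C=P(c1ccccc1)(c1ccccc1)c1ccccc1
Why: Wittig olefination of the only aldehyde with a stabilized ylide should give the (E)-dienone.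

Step 12
Reactants: 17 (3E,6S,8S,10Z)-8-[(tert-butyldimethylsilyl)oxy]-12-hydroxy-11-[(4-methoxyphenyl)methoxy]-6-methyl-5-methylidenedodeca-3,10-dien-2-one
Product: 18 (2Z,5S,7S,9E)-5-[(tert-butyldimethylsilyl)oxy]-2-[(4-methoxyphenyl)methoxy]-7-methyl-8-methylidene-11-oxododeca-2,9-dienal
Conditions: MnO2, CH2Cl2, rt
Reagents that add atoms: none
Why: Allylic oxidation by MnO2 unveils the 2-alkoxy-2-enal last, after all hydride steps.

Step 13
Reactants: 18 (2Z,5S,7S,9E)-5-[(tert-butyldimethylsilyl)oxy]-2-[(4-methoxyphenyl)methoxy]-7-methyl-8-methylidene-11-oxododeca-2,9-dienal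
Product: 20 1-[(3R,4S,4aR,6S,8S,8aS)-6-[(tert-butyldimethylsilyl)oxy]-3-hydroxy-4-[(4-methoxyphenyl)methoxy]-8,8a-dimethyl-3,4,4a,5,6,7,8,8a-octahydronaphthalen-2-yl]ethan-1-one, via enone aldehyde 19 (not isolated)
Conditions: Fe(acac)3 (0.3 equiv), PhSiH3 (1.2 equiv), EtOH/THF, high dilution, 0 °C → rt; then PMe3 (2 equiv), rt
Reagents that add atoms: none
Why: Proposed new method: hydrogen-atom transfer from the iron hydride to the terminal methylene of the 5-methylidene-3-en-2-one (the only unhindered 1,1-disubstituted alkene) gives a radical delocalized over the dienone which, as such or after reduction to the trivalent-iron dienolate, bonds through its γ-carbon to the β-carbon of the 2-alkoxy-enal (6-exo-trig conjugate addition closing ring A and creating the quaternary carbon, attack through the α-carbon needing an eight-membered ring), and protonation leaves aldehyde 19 with the (E)-enone restored; trimethylphosphine then adds to the enone β-carbon and the phosphonium enolate closes ring B by a 6-(enolexo)-exo-trig aldol addition before β-elimination of the phosphine. The closest known reaction types are Fe(acac)3/PhSiH3 reductive olefin–acceptor coupling and radical–polar crossover annulation, cobalt-hydride Michael cycloreduction of enones, and the phosphine-mediated intramolecular Morita–Baylis–Hillman reaction; what is new is the vinylogous (δ-hydrogen, γ-carbon) variant and its telescoping. Ring A should form through a chair with the C-methyl group and the enal equatorial and the silyloxy group axial, the rigid enone chain taking the equatorial and the new methyl the axial position on the quaternary carbon, which gives the trans relation that becomes the trans ring fusion. The ether-bearing carbon is epimerizable in 19 and should enter ring B equatorial, and the carbinol carbon, formed in a reversible aldol step, should settle with its hydroxyl pseudoaxial (A(1,2) strain against the acetyl group) and cis to the neighbouring ether. The step needs hydrogen-atom transfer to the diene terminus rather than to the enal alkene and no second reduction of the regenerated enone; the accessibility of the terminal CH2, the neopentyl position of the new enone and a bare excess of silane are relied on for this.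

Step 14
Reactants: 20 1-[(3R,4S,4aR,6S,8S,8aS)-6-[(tert-butyldimethylsilyl)oxy]-3-hydroxy-4-[(4-methoxyphenyl)methoxy]-8,8a-dimethyl-3,4,4a,5,6,7,8,8a-octahydronaphthalen-2-yl]ethan-1-one
Product: 21 1-[(2S,3R,4S,4aR,6S,8S,8aR)-6-[(tert-butyldimethylsilyl)oxy]-3-hydroxy-4-[(4-methoxyphenyl)methoxy]-8,8a-dimethyldecahydronaphthalen-2-yl]ethan-1-one
Conditions: [Ir(cod)(PCy3)(py)]PF6 (10 mol %), H2 (1 atm), CH2Cl2, 0 °C → rt
Reagents that add atoms: none
Why: Hydroxyl-directed homogeneous hydrogenation delivers hydrogen from the face of the allylic alcohol, which is also the face opposite the angular methyl group, and so should place the acetyl group axial and syn to that methyl.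

Step 15
Reactants: 21 1-[(2S,3R,4S,4aR,6S,8S,8aR)-6-[(tert-butyldimethylsilyl)oxy]-3-hydroxy-4-[(4-methoxyphenyl)methoxy]-8,8a-dimethyldecahydronaphthalen-2-yl]ethan-1-one
Product: 22 (1S,2R,3R,4aR,5S,7S,8aR)-7-[(tert-butyldimethylsilyl)oxy]-1-[(4-methoxyphenyl)methoxy]-4a,5-dimethyl-3-(prop-1-en-2-yl)decahydronaphthalen-2-ol
Conditions: Zn, CH2Br2, TiCl4, THF/CH2Cl2, 0 °C → rt
Reagents that add atoms: dibromomethane, BrCBr
Why: Takai–Lombardo methylenation is non-basic, so the contra-thermodynamic axial acetyl centre should not epimerize and the β-hydroxy ketone should not undergo retro-aldol cleavage.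

Step 16
Reactants: 22 (1S,2R,3R,4aR,5S,7S,8aR)-7-[(tert-butyldimethylsilyl)oxy]-1-[(4-methoxyphenyl)methoxy]-4a,5-dimethyl-3-(prop-1-en-2-yl)decahydronaphthalen-2-ol
Product: 23 (1S,2R,3R,4aR,5S,7S,8aR)-7-[(tert-butyldimethylsilyl)oxy]-4a,5-dimethyl-3-(prop-1-en-2-yl)decahydronaphthalene-1,2-diol
Conditions: DDQ, CH2Cl2/pH 7 buffer, 0 °C
Reagents that add atoms: none
Why: Oxidative cleavage of the 4-methoxybenzyl ether in wet medium frees the equatorial hydroxyl without touching the isopropenyl group or the silyl ether.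

Step 17
Reactants: 23 (1S,2R,3R,4aR,5S,7S,8aR)-7-[(tert-butyldimethylsilyl)oxy]-4a,5-dimethyl-3-(prop-1-en-2-yl)decahydronaphthalene-1,2-diol; 24 (2E)-3-methylpent-2-enoic acid
Product: 26 (1S,2R,3R,4aR,5S,7S,8aR)-7-[(tert-butyldimethylsilyl)oxy]-2-hydroxy-4a,5-dimethyl-3-(prop-1-en-2-yl)decahydronaphthalen-1-yl (2E)-3-methylpent-2-enoate, via mixed anhydride 25 (not isolated)
Conditions: 24, 2,4,6-trichlorobenzoyl chloride, Et3N, THF, rt; then 23, DMAP, toluene, rt
Reagents that add atoms: 2,4,6-trichlorobenzoyl chloride, O=C(Cl)c1c(Cl)cc(Cl)cc1Cl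
Why: Yamaguchi esterification should acylate the equatorial hydroxyl in preference to the axial one, which is flanked by the axial isopropenyl group.

Step 18
Reactants: 26 (1S,2R,3R,4aR,5S,7S,8aR)-7-[(tert-butyldimethylsilyl)oxy]-2-hydroxy-4a,5-dimethyl-3-(prop-1-en-2-yl)decahydronaphthalen-1-yl (2E)-3-methylpent-2-enoate
Product: 27 (1S,2R,3R,4aR,5S,7S,8aR)-2,7-dihydroxy-4a,5-dimethyl-3-(prop-1-en-2-yl)decahydronaphthalen-1-yl (2E)-3-methylpent-2-enoate
Conditions: HF·pyridine, THF, 0 °C → rt
Reagents that add atoms: none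
Why: Fluoride-mediated desilylation under mildly acidic conditions avoids acyl migration in the cis-hydroxy ester and gives the target.

**Compound list**

1 | (3R)-5-methoxy-3-methyl-5-oxopentanoic acid | COC(=O)C[C@H](C)CC(=O)O | starting material
2 | (3S)-5-hydroxy-3-methylpentanoic acid (as lithium salt in the flask) | OC(=O)C[C@@H](C)CCO | intermediate
3 | (4S)-4-methyloxan-2-one | O=C1C[C@@H](C)CCO1 | intermediate
4 | (3S)-5-hydroxy-N-methoxy-N,3-dimethylpentanamide | CON(C)C(=O)C[C@@H](C)CCO | intermediate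
5 | (3S)-N-methoxy-N,3-dimethyl-5-oxopentanamide | CON(C)C(=O)C[C@@H](C)CC=O | intermediate
6 | (3S,5R)-5-hydroxy-N-methoxy-N,3-dimethyloct-7-enamide | CON(C)C(=O)C[C@@H](C)C[C@H](O)CC=C | intermediate
7 | (3S,5R)-5-[(tert-butyldimethylsilyl)oxy]-N-methoxy-N,3-dimethyloct-7-enamide | CON(C)C(=O)C[C@@H](C)C[C@H](O[Si](C)(C)C(C)(C)C)CC=C | intermediate
8 | (3S,5S)-5-[(tert-butyldimethylsilyl)oxy]-N-methoxy-N,3-dimethyl-6-(1,2,4-trioxolan-3-yl)hexanamide (ozonide, both epimers at the trioxolane carbon) | CON(C)C(=O)C[C@@H](C)C[C@H](O[Si](C)(C)C(C)(C)C)CC1OCOO1 | intermediate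
9 | (3S,5S)-5-[(tert-butyldimethylsilyl)oxy]-N-methoxy-N,3-dimethyl-7-oxoheptanamide | CON(C)C(=O)C[C@@H](C)C[C@H](O[Si](C)(C)C(C)(C)C)CC=O | intermediate
10 | ethyl 2-diazo-2-(diethoxyphosphoryl)acetate | CCOC(=O)C(=[N+]=[N-])P(=O)(OCC)OCC | starting material
11 | (4-methoxyphenyl)methanol | COc1ccc(CO)cc1 | starting material
12 | ethyl 2-(diethoxyphosphoryl)-2-[(4-methoxyphenyl)methoxy]acetate (racemic) | CCOC(=O)C(OCc1ccc(OC)cc1)P(=O)(OCC)OCC | intermediate
13 | ethyl (2Z,5S,7S)-5-[(tert-butyldimethylsilyl)oxy]-9-[methoxy(methyl)amino]-2-[(4-methoxyphenyl)methoxy]-7-methyl-9-oxonon-2-enoate | CON(C)C(=O)C[C@@H](C)C[C@H](O[Si](C)(C)C(C)(C)C)C/C=C(\OCc1ccc(OC)cc1)C(=O)OCC | intermediate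
14 | (3S,5S,7Z)-5-[(tert-butyldimethylsilyl)oxy]-9-hydroxy-8-[(4-methoxyphenyl)methoxy]-3-methylnon-7-enal | O=CC[C@@H](C)C[C@H](O[Si](C)(C)C(C)(C)C)C/C=C(\OCc1ccc(OC)cc1)CO | intermediate
15 | (3S,5S,7Z)-5-[(tert-butyldimethylsilyl)oxy]-2-[(dimethylamino)methyl]-9-hydroxy-8-[(4-methoxyphenyl)methoxy]-3-methylnon-7-enal (both C-2 epimers) | O=CC(CN(C)C)[C@@H](C)C[C@H](O[Si](C)(C)C(C)(C)C)C/C=C(\OCc1ccc(OC)cc1)CO | intermediate
16 | (3S,5S,7Z)-5-[(tert-butyldimethylsilyl)oxy]-9-hydroxy-8-[(4-methoxyphenyl)methoxy]-3-methyl-2-methylidenenon-7-enal | O=CC(=C)[C@@H](C)C[C@H](O[Si](C)(C)C(C)(C)C)C/C=C(\OCc1ccc(OC)cc1)CO | intermediate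
17 | (3E,6S,8S,10Z)-8-[(tert-butyldimethylsilyl)oxy]-12-hydroxy-11-[(4-methoxyphenyl)methoxy]-6-methyl-5-methylidenedodeca-3,10-dien-2-one | CC(=O)/C=C/C(=C)[C@@H](C)C[C@H](O[Si](C)(C)C(C)(C)C)C/C=C(\OCc1ccc(OC)cc1)CO | intermediate
18 | (2Z,5S,7S,9E)-5-[(tert-butyldimethylsilyl)oxy]-2-[(4-methoxyphenyl)methoxy]-7-methyl-8-methylidene-11-oxododeca-2,9-dienal | CC(=O)/C=C/C(=C)[C@@H](C)C[C@H](O[Si](C)(C)C(C)(C)C)C/C=C(\OCc1ccc(OC)cc1)C=O | intermediate
19 | (2S)-2-[(1R,2S,3S,5S)-5-[(tert-butyldimethylsilyl)oxy]-2,3-dimethyl-2-[(1E)-3-oxobut-1-en-1-yl]cyclohexyl]-2-[(4-methoxyphenyl)methoxy]acetaldehyde | CC(=O)/C=C/[C@]1(C)[C@@H](C)C[C@H](O[Si](C)(C)C(C)(C)C)C[C@H]1[C@H](OCc2ccc(OC)cc2)C=O | intermediate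
20 | 1-[(3R,4S,4aR,6S,8S,8aS)-6-[(tert-butyldimethylsilyl)oxy]-3-hydroxy-4-[(4-methoxyphenyl)methoxy]-8,8a-dimethyl-3,4,4a,5,6,7,8,8a-octahydronaphthalen-2-yl]ethan-1-one | CC(=O)C1=C[C@]2(C)[C@@H](C)C[C@H](O[Si](C)(C)C(C)(C)C)C[C@H]2[C@H](OCc3ccc(OC)cc3)[C@@H]1O | intermediate
21 | 1-[(2S,3R,4S,4aR,6S,8S,8aR)-6-[(tert-butyldimethylsilyl)oxy]-3-hydroxy-4-[(4-methoxyphenyl)methoxy]-8,8a-dimethyldecahydronaphthalen-2-yl]ethan-1-one | CC(=O)[C@H]1C[C@]2(C)[C@@H](C)C[C@H](O[Si](C)(C)C(C)(C)C)C[C@H]2[C@H](OCc3ccc(OC)cc3)[C@@H]1O | intermediate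
22 | (1S,2R,3R,4aR,5S,7S,8aR)-7-[(tert-butyldimethylsilyl)oxy]-1-[(4-methoxyphenyl)methoxy]-4a,5-dimethyl-3-(prop-1-en-2-yl)decahydronaphthalen-2-ol | C=C(C)[C@H]1C[C@]2(C)[C@@H](C)C[C@H](O[Si](C)(C)C(C)(C)C)C[C@H]2[C@H](OCc3ccc(OC)cc3)[C@@H]1O | intermediate
23 | (1S,2R,3R,4aR,5S,7S,8aR)-7-[(tert-butyldimethylsilyl)oxy]-4a,5-dimethyl-3-(prop-1-en-2-yl)decahydronaphthalene-1,2-diol | C=C(C)[C@H]1C[C@]2(C)[C@@H](C)C[C@H](O[Si](C)(C)C(C)(C)C)C[C@H]2[C@H](O)[C@@H]1O | intermediate
24 | (2E)-3-methylpent-2-enoic acid | CC/C(C)=C/C(=O)O | starting material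
25 | (2E)-3-methylpent-2-enoic 2,4,6-trichlorobenzoic anhydride | CC/C(C)=C/C(=O)OC(=O)c1c(Cl)cc(Cl)cc1Cl | intermediate
26 | (1S,2R,3R,4aR,5S,7S,8aR)-7-[(tert-butyldimethylsilyl)oxy]-2-hydroxy-4a,5-dimethyl-3-(prop-1-en-2-yl)decahydronaphthalen-1-yl (2E)-3-methylpent-2-enoate | C=C(C)[C@H]1C[C@]2(C)[C@@H](C)C[C@H](O[Si](C)(C)C(C)(C)C)C[C@H]2[C@H](OC(=O)/C=C(\C)CC)[C@@H]1O | intermediate
27 | (1S,2R,3R,4aR,5S,7S,8aR)-2,7-dihydroxy-4a,5-dimethyl-3-(prop-1-en-2-yl)decahydronaphthalen-1-yl (2E)-3-methylpent-2-enoate | C=C(C)[C@H]1C[C@]2(C)[C@@H](C)C[C@H](O)C[C@H]2[C@H](OC(=O)/C=C(\C)CC)[C@@H]1O | target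

**Step count and risks**

Total step count: 18. Longest linear sequence: 17 steps (steps 1–6 and 8–18; step 7 is a one-step branch).

Steps most likely to fail:

1. Step 13 (proposed new method). What may go wrong: hydrogen-atom transfer to the enal alkene or over-reduction of the regenerated enone instead of the diene terminus; poor control of the ring-fusion relationship in the bond formation at the quaternary carbon; stalling of phosphine addition at the hindered β-carbon. Fallback, from 16, with each operation of a known type: 1,2-addition of 1-propynylmagnesium bromide to the aldehyde gives the propargylic diol F1. Selective oxidation of its primary allylic alcohol (TEMPO, PhI(OAc)2) gives the enal F2. The alkene is now isolated and electron-rich, so Fe(acac)3/PhSiH3 generates an ordinary nucleophilic tertiary radical that closes ring A by 6-exo conjugate addition to the hydroxy aldehyde F3 (in equilibrium with its lactol). Meyer–Schuster rearrangement of the propargylic alcohol (Ph3PAuNTf2 cat., wet solvent) then gives the (E)-enone, which is compound 19; this is isolated and closed with PMe3 to 20 as a separate operation. The fallback comes back to the route at 19.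

2. Step 14. What may go wrong: hydrogen delivery from the wrong face, or epimerization of the axial acetyl centre to the more stable equatorial epimer during or after reduction. Fallback, from 20: the hydroxyl is capped as the triethylsilyl ether F4 (Et3SiOTf, 2,6-lutidine). Conjugate reduction with [(Ph3P)CuH]6 in wet benzene, with protonation of the copper enolate from the face opposite the angular methyl group, should give the saturated ketone F5. Removal of the triethylsilyl group (PPTS, MeOH) returns to the route at 21.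

3. Step 17. What may go wrong: acylation of the wrong hydroxyl, acyl migration within the cis-diol, or migration of the acid double bond out of conjugation under DMAP. Fallback, from 23: the diol is converted into its dibutylstannylene acetal F6 (Bu2SnO, toluene, reflux with removal of water). This is acylated without amine catalyst at 0 °C with (2E)-3-methylpent-2-enoyl chloride F7 (from 24 and oxalyl chloride); stannylene acetals of cis-diols pass the acyl group to the equatorial oxygen. The fallback comes back to the route at 26.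

Further compounds
F1 | step 13 | (6S,8S,10Z)-8-[(tert-butyldimethylsilyl)oxy]-11-[(4-methoxyphenyl)methoxy]-6-methyl-5-methylidenedodec-10-en-2-yne-4,12-diol (both C-4 epimers) | CC#CC(O)C(=C)[C@@H](C)C[C@H](O[Si](C)(C)C(C)(C)C)C/C=C(\OCc1ccc(OC)cc1)CO
F2 | step 13 | (2Z,5S,7S)-5-[(tert-butyldimethylsilyl)oxy]-9-hydroxy-2-[(4-methoxyphenyl)methoxy]-7-methyl-8-methylidenedodec-2-en-10-ynal (both C-9 epimers) | CC#CC(O)C(=C)[C@@H](C)C[C@H](O[Si](C)(C)C(C)(C)C)C/C=C(\OCc1ccc(OC)cc1)C=O
F3 | step 13 | (2S)-2-[(1R,2R,3S,5S)-5-[(tert-butyldimethylsilyl)oxy]-2-(1-hydroxybut-2-yn-1-yl)-2,3-dimethylcyclohexyl]-2-[(4-methoxyphenyl)methoxy]acetaldehyde (both carbinol epimers) | CC#CC(O)[C@]1(C)[C@@H](C)C[C@H](O[Si](C)(C)C(C)(C)C)C[C@H]1[C@H](OCc2ccc(OC)cc2)C=O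
F4 | step 14 | 1-[(3R,4S,4aR,6S,8S,8aS)-6-[(tert-butyldimethylsilyl)oxy]-4-[(4-methoxyphenyl)methoxy]-8,8a-dimethyl-3-[(triethylsilyl)oxy]-3,4,4a,5,6,7,8,8a-octahydronaphthalen-2-yl]ethan-1-one | CC(=O)C1=C[C@]2(C)[C@@H](C)C[C@H](O[Si](C)(C)C(C)(C)C)C[C@H]2[C@H](OCc3ccc(OC)cc3)[C@@H]1O[Si](CC)(CC)CC
F5 | step 14 | 1-[(2S,3R,4S,4aR,6S,8S,8aR)-6-[(tert-butyldimethylsilyl)oxy]-4-[(4-methoxyphenyl)methoxy]-8,8a-dimethyl-3-[(triethylsilyl)oxy]decahydronaphthalen-2-yl]ethan-1-one | CC(=O)[C@H]1C[C@]2(C)[C@@H](C)C[C@H](O[Si](C)(C)C(C)(C)C)C[C@H]2[C@H](OCc3ccc(OC)cc3)[C@@H]1O[Si](CC)(CC)CC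
F6 | step 17 | O,O'-dibutylstannylene acetal (2,2-dibutyl-1,3,2-dioxastannolane) of diol 23 | C=C(C)[C@H]1C[C@]2(C)[C@@H](C)C[C@H](O[Si](C)(C)C(C)(C)C)C[C@H]2[C@@H]3O[Sn](CCCC)(CCCC)O[C@H]13
F7 | step 17 | (2E)-3-methylpent-2-enoyl chloride | CC/C(C)=C/C(=O)Cl
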